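## Retrosynthetic overview

1. Target 25 ⇒ C7–C8 bond (anti-aldol, then CHO → CH2OH): guaiacyl aldehyde 5 (ring A) + aryloxyacetaldehyde 22; both side-chain stereocentres come from this step.
2. 22 ⇒ trans-dihydrobenzofuran 21 (methyl ester → CH2OH, Weinreb amide → CHO, acetal → CHO).
3. Key step: 21 ⇒ (R)-flavanone 19 by oxidative ring contraction (1,2-shift of the ring C aryl carbon, pyranone → dihydrofuran); 19 by kinetic resolution of racemic 18.
4. 18 ⇒ 2'-hydroxychalcone 16 (oxa-Michael) ⇒ 5-acetylvanillin 8 (ring C) + syringaldehyde ether 15 (ring B), joined by Claisen–Schmidt condensation.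
5. Ring order: the three arenes are bought (catechol for rings A and C, p-cresol for ring B); the only ring made is the O-heterocycle, closed as a chromanone and then contracted to the dihydrobenzofuran.

Assumption: the SMILES is read as 7S,8R (erythro) in the arylglycerol unit and 2R,3S (trans) in the dihydrobenzofuran; lignan numbering C7–C9 is used for the side chain.

## Route

Step 1
Reactants: 1 catechol
Product: 2 guaiacol
Conditions: MeI (0.95 equiv), K2CO3, acetone, 56 °C
Reagents that add atoms: iodomethane, CI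
Why: Williamson O-methylation; the first methylation lowers the acidity of the remaining OH and a slight deficit of MeI limits over-methylation to veratrole, which is removed by base extraction.

Step 2
Reactants: 2 guaiacol
Product: 4 vanillin, via vanillylmandelic acid 3 (not isolated)
Conditions: OHCCO2H, NaOH, H2O, 30 °C; then O2 (air), CuSO4 (cat.), 95 °C; then H2SO4
Reagents that add atoms: glyoxylic acid, O=CC(=O)O
Why: Electrophilic para-hydroxyalkylation of the phenoxide by glyoxylate followed by copper-catalysed aerobic oxidative decarboxylation of the mandelate (the technical glyoxylic acid route to vanillin).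

Step 3
Reactants: 4 vanillin
Product: 5 vanillin acetate (4-formyl-2-methoxyphenyl acetate)
Conditions: Ac2O, pyridine, 25 °C
Reagents that add atoms: acetic anhydride, CC(=O)OC(C)=O
Why: Phenol O-acylation; the acetate makes the aldehyde electrophilic enough to act as aldol acceptor in step 14 and is cleaved there.

Step 4
Reactants: 4 vanillin
Product: 6 5-iodovanillin
Conditions: N-iodosuccinimide, TFA (cat.), MeCN, 25 °C
Reagents that add atoms: N-iodosuccinimide, O=C1CCC(=O)N1I
Why: Electrophilic aromatic iodination directed by the phenol to its only free ortho position.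

Step 5
Reactants: 6 5-iodovanillin
Product: 8 5-acetylvanillin (3-acetyl-4-hydroxy-5-methoxybenzaldehyde), via aryl methyl dioxolane 7 (not isolated)
Conditions: 2-(vinyloxy)ethanol, Pd(OAc)2 (3 mol %), dppp (6 mol %), K2CO3, H2O–DMF, 90 °C; then 2 M HCl, 25 °C
Reagents that add atoms: 2-(vinyloxy)ethanol, C=COCCO; water, O
Why: Internal-selective Heck arylation of a hydroxyalkyl vinyl ether (cationic palladium pathway with a bidentate phosphine) traps the product as the cyclic ketal, and acid hydrolysis releases the methyl ketone.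

Step 6
Reactants: 9 p-cresol
Product: 12 3,5-dibromo-4-hydroxybenzaldehyde, via 2,6-dibromo-4-methylphenol 10 (not isolated), via 2,6-dibromo-4-(dibromomethyl)phenol 11 (not isolated)
Conditions: Br2 (4.1 equiv), 1,2-dichlorobenzene, 35 °C then 150 °C; then H2O, 100 °C
Reagents that add atoms: bromine, BrBr; water, O
Why: Electrophilic ring bromination ortho to OH, then thermal benzylic bromination to the benzal bromide and hydrolysis to the aldehyde (technical route to this aldehyde).

Step 7
Reactants: 12 3,5-dibromo-4-hydroxybenzaldehyde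
Product: 13 syringaldehyde
Conditions: NaOMe, CuCl (cat.), DMF–MeOH, 115 °C; then HCl
Reagents that add atoms: sodium methoxide, C[O-].[Na+]
Why: Copper-catalysed Ullmann-type methoxylation of both aryl bromides (technical route to syringaldehyde).

Step 8
Reactants: 13 syringaldehyde; 14 2-chloro-N-methoxy-N-methylacetamide
Product: 15 2-(4-formyl-2,6-dimethoxyphenoxy)-N-methoxy-N-methylacetamide
Conditions: K2CO3, NaI (cat.), DMF, 70 °C
Reagents that add atoms: none
Why: Williamson etherification (SN2) with a reactive α-chloro amide; the Weinreb amide is a latent aldehyde that is inert to the conditions of steps 9–12.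

Step 9
Reactants: 8 5-acetylvanillin; 15 Weinreb amide aldehyde
Product: 16 (E)-2'-hydroxychalcone
Conditions: KOH, EtOH–H2O, 25 °C; then AcOH
Reagents that add atoms: none
Why: Claisen–Schmidt condensation; in KOH the formyl group of 8 is para to a phenoxide (a vinylogous carboxylate) and does not act as acceptor, so the acetyl enolate condenses only with the non-phenolic aldehyde 15 and E1cB dehydration gives the E-enone.

Step 10
Reactants: 16 chalcone
Product: 18 racemic flavanone dimethyl acetal, via chalcone dimethyl acetal 17 (not isolated)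
Conditions: HC(OMe)3, TsOH·H2O (5 mol %), MeOH, 25 °C; then NaOAc, 65 °C
Reagents that add atoms: trimethyl orthoformate, COC(OC)OC
Why: Chemoselective acetalisation of the aryl aldehyde (the hydrogen-bonded enone is untouched), then base-catalysed 6-endo intramolecular oxa-Michael addition (chalcone–flavanone isomerisation), giving the flavanone as the racemate.

Step 11
Reactants: 18 racemic flavanone
Product: 19 (2R)-flavanone dimethyl acetal
Conditions: RuCl[(S,S)-TsDPEN](p-cymene) (1 mol %), HCO2Na, H2O–EtOAc, 30 °C, stopped at about 55% conversion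
Reagents that add atoms: none
Why: Noyori–Ikariya asymmetric transfer hydrogenation used as a kinetic resolution: the (S,S) catalyst forms 4S benzylic alcohols and so reduces the 2S ketone (to the cis 2S,4S flavan-4-ol, removed by chromatography) much faster than the 2R ketone, which is recovered in high ee at no more than 50% yield.

Step 12
Reactants: 19 (2R)-flavanone
Product: 21 methyl (2R,3R)-trans-2-aryl-2,3-dihydrobenzofuran-3-carboxylate, via 4-methoxy-2H-chromene enol ether 20 (not isolated)
Conditions: PhI(OAc)2 (1.2 equiv), H2SO4, HC(OMe)3, 0 → 25 °C; NaHCO3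
Reagents that add atoms: trimethyl orthoformate, COC(OC)OC
Why: Hypervalent iodine oxidative ring contraction of a flavanone: the iodane attacks enol ether 20 at C3 anti to the 2-aryl group, and the ring C aryl carbon then shifts from the ketal carbon C4 to C3 with loss of PhI (1,2-aryl shift, six- to five-membered O-ring), so C2 keeps its R configuration and the new C3 centre is set trans to it.

Step 13
Reactants: 21 dihydrobenzofuran ester
Product: 22 (2R,3S)-dialdehyde alcohol
Conditions: LiAlH4, THF, −20 → 0 °C; then 1 M HCl, THF, 25 °C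
Reagents that add atoms: water, O
Why: Hydride reduction: LiAlH4 takes the methyl ester to the primary alcohol while the Weinreb amide stops at its chelated tetrahedral adduct; the acidic work-up collapses that adduct to the aldehyde and hydrolyses the aryl dimethyl acetal, and no stereocentre is involved.

Step 14
Reactants: 22 dialdehyde alcohol; 5 vanillin acetate
Product: 25 target CID53356209, via anti-aldol aldehyde 23 (not isolated), via diol acetate 24 (not isolated)
Conditions: L-proline (20 mol %), 5 (6 equiv), DMF, 4 °C, 22 added over 24 h; then NaBH(OAc)3, AcOH, MeCN, −20 °C; then K2CO3, MeOH, 0 °C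
Reagents that add atoms: none
Why: Proposed new method: an L-proline-catalysed direct cross-aldol in which an α-aryloxyacetaldehyde (the hindered syringyl ether 22) is the enamine donor and an aromatic aldehyde the acceptor, telescoped with hydroxyl-directed reduction, as a one-flask entry to erythro arylglycerol β-aryl ethers; the E-enamine (aryloxy group anti to nitrogen) attacks the re face of 5 through the carboxylic-acid-bound chair-like Houk–List transition state with the aryl group of 5 pseudo-equatorial, giving the anti (2S,3S) aldol 23, which is 7S,8R after reduction; the non-enolisable, acetate-activated acceptor in sixfold excess and slow addition of 22 suppress donor self-aldolisation, the electron-rich ring C aldehyde of 22 is a far poorer acceptor than 5, NaBH(OAc)3 reduces only the β-hydroxy aliphatic aldehyde (intramolecular hydride delivery) and leaves the aryl aldehydes, and methanolysis removes the acetate; closest known reaction type: proline-catalysed enamine cross-aldol of aldehyde donors (including α-alkoxy and α-silyloxy acetaldehydes) with aldehyde acceptors, which is anti-selective but, as far as I know, not shown for α-aryloxy donors or for this bond of lignin-type ethers.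

## Compound list

1 | catechol (benzene-1,2-diol) | Oc1ccccc1O | starting material
2 | guaiacol (2-methoxyphenol) | COc1ccccc1O | intermediate
3 | 4-hydroxy-3-methoxymandelic acid (vanillylmandelic acid; racemic; not isolated) | COc1cc(C(O)C(=O)O)ccc1O | intermediate
4 | vanillin (4-hydroxy-3-methoxybenzaldehyde) | COc1cc(C=O)ccc1O | intermediate
5 | 4-formyl-2-methoxyphenyl acetate (vanillin acetate) | COc1cc(C=O)ccc1OC(C)=O | intermediate
6 | 4-hydroxy-3-iodo-5-methoxybenzaldehyde (5-iodovanillin) | COc1cc(C=O)cc(I)c1O | intermediate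
7 | 4-hydroxy-3-methoxy-5-(2-methyl-1,3-dioxolan-2-yl)benzaldehyde (not isolated) | COc1cc(C=O)cc(C2(C)OCCO2)c1O | intermediate
8 | 3-acetyl-4-hydroxy-5-methoxybenzaldehyde (5-acetylvanillin) | COc1cc(C=O)cc(C(C)=O)c1O | intermediate
9 | p-cresol (4-methylphenol) | Cc1ccc(O)cc1 | starting material
10 | 2,6-dibromo-4-methylphenol (not isolated) | Cc1cc(Br)c(O)c(Br)c1 | intermediate
11 | 2,6-dibromo-4-(dibromomethyl)phenol (not isolated) | BrC(Br)c1cc(Br)c(O)c(Br)c1 | intermediate
12 | 3,5-dibromo-4-hydroxybenzaldehyde | O=Cc1cc(Br)c(O)c(Br)c1 | intermediate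
13 | syringaldehyde (4-hydroxy-3,5-dimethoxybenzaldehyde) | COc1cc(C=O)cc(OC)c1O | intermediate
14 | 2-chloro-N-methoxy-N-methylacetamide | CON(C)C(=O)CCl | starting material
15 | 2-(4-formyl-2,6-dimethoxyphenoxy)-N-methoxy-N-methylacetamide | CON(C)C(=O)COc1c(OC)cc(C=O)cc1OC | intermediate
16 | 2-{4-[(E)-3-(5-formyl-2-hydroxy-3-methoxyphenyl)-3-oxoprop-1-en-1-yl]-2,6-dimethoxyphenoxy}-N-methoxy-N-methylacetamide | CON(C)C(=O)COc1c(OC)cc(/C=C/C(=O)c2cc(C=O)cc(OC)c2O)cc1OC | intermediate
17 | 2-{4-[(E)-3-(5-(dimethoxymethyl)-2-hydroxy-3-methoxyphenyl)-3-oxoprop-1-en-1-yl]-2,6-dimethoxyphenoxy}-N-methoxy-N-methylacetamide (not isolated) | CON(C)C(=O)COc1c(OC)cc(/C=C/C(=O)c2cc(C(OC)OC)cc(OC)c2O)cc1OC | intermediate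
18 | rac-2-{4-[6-(dimethoxymethyl)-8-methoxy-4-oxochroman-2-yl]-2,6-dimethoxyphenoxy}-N-methoxy-N-methylacetamide | CON(C)C(=O)COc1c(OC)cc(C2Oc3c(OC)cc(C(OC)OC)cc3C(=O)C2)cc1OC | intermediate
19 | 2-{4-[(2R)-6-(dimethoxymethyl)-8-methoxy-4-oxochroman-2-yl]-2,6-dimethoxyphenoxy}-N-methoxy-N-methylacetamide | CON(C)C(=O)COc1c(OC)cc([C@@H]2Oc3c(OC)cc(C(OC)OC)cc3C(=O)C2)cc1OC | intermediate
20 | 2-{4-[(2R)-6-(dimethoxymethyl)-4,8-dimethoxy-2H-chromen-2-yl]-2,6-dimethoxyphenoxy}-N-methoxy-N-methylacetamide (not isolated) | CON(C)C(=O)COc1c(OC)cc([C@@H]2Oc3c(OC)cc(C(OC)OC)cc3C(OC)=C2)cc1OC | intermediate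
21 | methyl (2R,3R)-5-(dimethoxymethyl)-2-{3,5-dimethoxy-4-[2-(methoxy(methyl)amino)-2-oxoethoxy]phenyl}-7-methoxy-2,3-dihydro-1-benzofuran-3-carboxylate (2,3-trans) | CON(C)C(=O)COc1c(OC)cc([C@@H]2Oc3c(OC)cc(C(OC)OC)cc3[C@H]2C(=O)OC)cc1OC | intermediate
22 | (2R,3S)-2-[3,5-dimethoxy-4-(2-oxoethoxy)phenyl]-3-(hydroxymethyl)-7-methoxy-2,3-dihydro-1-benzofuran-5-carbaldehyde | O=CCOc1c(OC)cc([C@@H]2Oc3c(OC)cc(C=O)cc3[C@H]2CO)cc1OC | intermediate
23 | 4-[(1S,2S)-2-{4-[(2R,3S)-5-formyl-3-(hydroxymethyl)-7-methoxy-2,3-dihydro-1-benzofuran-2-yl]-2,6-dimethoxyphenoxy}-1-hydroxy-3-oxopropyl]-2-methoxyphenyl acetate (anti aldol; not isolated) | COc1cc([C@H](O)[C@@H](C=O)Oc2c(OC)cc([C@@H]3Oc4c(OC)cc(C=O)cc4[C@H]3CO)cc2OC)ccc1OC(C)=O | intermediate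
24 | 4-[(1S,2R)-2-{4-[(2R,3S)-5-formyl-3-(hydroxymethyl)-7-methoxy-2,3-dihydro-1-benzofuran-2-yl]-2,6-dimethoxyphenoxy}-1,3-dihydroxypropyl]-2-methoxyphenyl acetate (not isolated) | COc1cc([C@H](O)[C@@H](CO)Oc2c(OC)cc([C@@H]3Oc4c(OC)cc(C=O)cc4[C@H]3CO)cc2OC)ccc1OC(C)=O | intermediate
25 | (2R,3S)-2-{4-[(1S,2R)-1,3-dihydroxy-1-(4-hydroxy-3-methoxyphenyl)propan-2-yl]oxy-3,5-dimethoxyphenyl}-3-(hydroxymethyl)-7-methoxy-2,3-dihydro-1-benzofuran-5-carbaldehyde (CID53356209) | COc1cc([C@H](O)[C@@H](CO)Oc2c(OC)cc([C@@H]3Oc4c(OC)cc(C=O)cc4[C@H]3CO)cc2OC)ccc1O | target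

## Step count and risks

Total steps: 14. Longest linear sequence: 10 steps (1, 2, 4, 5, 9, 10, 11, 12, 13, 14).

The three steps most likely to fail:

**Step 14 (proposed aldol).** Risks are self-aldolisation of 22, a modest anti:syn ratio with an aromatic acceptor, and over-reduction of the aryl aldehydes. The fallback is a known auxiliary-controlled glycolate aldol; it sets out from 21 and comes back to the route at 25.
- Cp2Zr(H)Cl (THF, 25 °C) reduces only the Weinreb amide of 21 and gives methyl (2R,3R)-5-(dimethoxymethyl)-2-[3,5-dimethoxy-4-(2-oxoethoxy)phenyl]-7-methoxy-2,3-dihydro-1-benzofuran-3-carboxylate F1.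
- Chlorite oxidation buffered at pH 6.5 (NaClO2, 2-methyl-2-butene, phosphate, t-BuOH–H2O) gives the aryloxyacetic acid F2.
- The pivaloyl mixed anhydride and lithiated (S)-4-benzyl-1,3-oxazolidin-2-one give the N-(aryloxyacetyl)oxazolidinone F3.
- Bu2BOTf/i-Pr2NEt enolisation and addition of 5 at −78 °C give the Evans syn aldol adduct F4 (7R at the carbinol, aryloxy carbon already as in the target).
- Mitsunobu inversion of the benzylic carbinol (4-nitrobenzoic acid, PPh3, DIAD) gives the 7S 4-nitrobenzoate F5.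
- LiBH4 (THF–MeOH, 0 °C) cleaves the auxiliary to the C9 alcohol, reduces the ring ester to CH2OH and removes the 4-nitrobenzoate and the aryl acetate, giving the target dimethyl acetal F6; an aqueous citric acid work-up hydrolyses the acetal to 25.

**Step 12 (ring contraction).** Risks are competing migration of the 2-aryl group (isoflavone), dehydrogenation to the flavone, and acid-induced erosion at C2. The fallback keeps the 1,2-aryl shift but separates activation from migration; it sets out from 19 and comes back at 21. CuBr2 (EtOAc–CHCl3, 60 °C) α-brominates the ketone to the 2,3-trans bromide 2-{4-[(2S,3S)-3-bromo-6-(dimethoxymethyl)-8-methoxy-4-oxochroman-2-yl]-2,6-dimethoxyphenoxy}-N-methoxy-N-methylacetamide F7. AgBF4 in HC(OMe)3–MeOH (50 °C) then converts its dimethyl ketal, by silver-assisted 1,2-aryl shift anti to bromide (α-halo ketal rearrangement), into the same trans ester 21.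

**Step 9 (Claisen–Schmidt with a free formyl group).** The risk is self-condensation of 8 if phenoxide deactivation of its aldehyde is incomplete. The fallback masks the aldehyde first; it sets out from 8 and comes back at 17. 8 is acetalised (HC(OMe)3, MeOH, TsOH cat., 25 °C) to 1-[5-(dimethoxymethyl)-2-hydroxy-3-methoxyphenyl]ethan-1-one F8, which has no electrophilic site. Condensation of F8 with 15 (KOH, EtOH; NH4Cl work-up) gives 17 directly, and heating with NaOAc as in step 10 gives 18.

Further compounds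

F1 | step 14 | methyl (2R,3R)-5-(dimethoxymethyl)-2-[3,5-dimethoxy-4-(2-oxoethoxy)phenyl]-7-methoxy-2,3-dihydro-1-benzofuran-3-carboxylate | O=CCOc1c(OC)cc([C@@H]2Oc3c(OC)cc(C(OC)OC)cc3[C@H]2C(=O)OC)cc1OC
F2 | step 14 | 2-{4-[(2R,3R)-5-(dimethoxymethyl)-7-methoxy-3-(methoxycarbonyl)-2,3-dihydro-1-benzofuran-2-yl]-2,6-dimethoxyphenoxy}acetic acid | OC(=O)COc1c(OC)cc([C@@H]2Oc3c(OC)cc(C(OC)OC)cc3[C@H]2C(=O)OC)cc1OC
F3 | step 14 | methyl (2R,3R)-2-{4-[2-((S)-4-benzyl-2-oxo-1,3-oxazolidin-3-yl)-2-oxoethoxy]-3,5-dimethoxyphenyl}-5-(dimethoxymethyl)-7-methoxy-2,3-dihydro-1-benzofuran-3-carboxylate | O=C(COc1c(OC)cc([C@@H]2Oc3c(OC)cc(C(OC)OC)cc3[C@H]2C(=O)OC)cc1OC)N4[C@@H](Cc5ccccc5)COC4=O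
F4 | step 14 | Evans syn aldol adduct of F3 with 5 (carbinol 7R, aryloxy carbon as in the target, N-acyl (S)-4-benzyloxazolidinone, aryl acetate) | COc1cc([C@@H](O)[C@@H](C(=O)N2[C@@H](Cc3ccccc3)COC2=O)Oc2c(OC)cc([C@@H]3Oc4c(OC)cc(C(OC)OC)cc4[C@H]3C(=O)OC)cc2OC)ccc1OC(C)=O
F5 | step 14 | 4-nitrobenzoate of the C7-inverted aldol adduct (carbinol carbon 7S) | COc1cc([C@H](OC(=O)c2ccc(cc2)[N+](=O)[O-])[C@@H](C(=O)N2[C@@H](Cc3ccccc3)COC2=O)Oc2c(OC)cc([C@@H]3Oc4c(OC)cc(C(OC)OC)cc4[C@H]3C(=O)OC)cc2OC)ccc1OC(C)=O
F6 | step 14 | dimethyl acetal of 25: (1S,2R)-2-{4-[(2R,3S)-5-(dimethoxymethyl)-3-(hydroxymethyl)-7-methoxy-2,3-dihydro-1-benzofuran-2-yl]-2,6-dimethoxyphenoxy}-1-(4-hydroxy-3-methoxyphenyl)propane-1,3-diol | COc1cc([C@H](O)[C@@H](CO)Oc2c(OC)cc([C@@H]3Oc4c(OC)cc(C(OC)OC)cc4[C@H]3CO)cc2OC)ccc1O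
F7 | step 12 | 2-{4-[(2S,3S)-3-bromo-6-(dimethoxymethyl)-8-methoxy-4-oxochroman-2-yl]-2,6-dimethoxyphenoxy}-N-methoxy-N-methylacetamide (2,3-trans) | CON(C)C(=O)COc1c(OC)cc([C@@H]2Oc3c(OC)cc(C(OC)OC)cc3C(=O)[C@H]2Br)cc1OC
F8 | step 9 | 1-[5-(dimethoxymethyl)-2-hydroxy-3-methoxyphenyl]ethan-1-one | COc1cc(C(OC)OC)cc(C(C)=O)c1O
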